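The target is divided at C13–C14 (B-alkyl Suzuki coupling) into a hydroazulene enol triflate and an oxepane-fused cyclohexane. The latter rests on one disconnection: the adjacent, trans-related C11 (tertiary, carrying the C12–C13 linker) and C31 (quaternary, with methyl C32 and C33), which lie between the oxygenated carbons C5 and C8 of the cyclohexane ring, are the β- and α-carbons of a 2-methylcyclohexenone. One copper-catalysed operation adds vinyl to C11 enantioselectively and allylates the enolate at C31, forming C11–C12 and C31–C33. The precursor is 4,4-dimethoxy-2-methylcyclohex-2-en-1-one, a reduced quinone monoketal whose C8 ketal stores the later tertiary alcohol.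

Key step: step 3

Remark on numbering: atom labels (C2, C5, C8 … C35) are the positions of the atoms in the target SMILES; intermediates are described with these labels.
Assumption: in step 3 the antipode of the ferrocenyl diphosphine, and in step 20 the antipode of the diisopinocampheylboron triflate, is the one that gives the drawn configuration (for step 20 the (−)-reagent is taken to attack the aldehyde Si face); the sense is to be confirmed by correlation on first use.

**Left half (oxepane–cyclohexane)**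

Step 1
Reactants: 1 4-methoxy-2-methylphenol
Product: 2 4,4-dimethoxy-2-methylcyclohexa-2,5-dien-1-one
Conditions: PhI(OAc)2, MeOH, 0 °C
Reagents that add atoms: methanol, CO
Why: Oxidative dearomatisation: the iodane oxidises the phenol to a cation that methanol traps para to the oxygen, giving the quinone monoketal.

Step 2
Reactants: 2 4,4-dimethoxy-2-methylcyclohexa-2,5-dien-1-one
Product: 3 4,4-dimethoxy-2-methylcyclohex-2-en-1-one
Conditions: H2 (1 atm), RhCl(PPh3)3 (3 mol%), benzene, rt
Reagents that add atoms: none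
Why: Homogeneous alkene hydrogenation should saturate the unsubstituted cis-disubstituted C=C much faster than the methyl-bearing trisubstituted one, and the neutral medium avoids loss of methanol and rearomatisation.

Step 3
Reactants: 3 4,4-dimethoxy-2-methylcyclohex-2-en-1-one; 4 vinylmagnesium bromide; 5 allyl iodide
Product: 7 (2R,3R)-2-allyl-4,4-dimethoxy-2-methyl-3-vinylcyclohexan-1-one (allyl and vinyl trans), via bromomagnesium enolate 6 (not isolated)
Conditions: CuBr·SMe2 (5 mol%), reversed-Josiphos-type ferrocenyl diphosphine (6 mol%), CH2=CHMgBr (slow addition), t-BuOMe, −78 °C; then allyl iodide, DMPU, −78 → 0 °C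
Reagents that add atoms: none
Why: Transmetalation gives a ligand-bound vinylcopper species that π-complexes the enone, adds oxidatively at C11 (a trivalent copper σ-complex) and reductively eliminates, forming C11–C12 and a magnesium enolate whose double bond is fixed between C5 and C31; allyl iodide then alkylates this enolate at C31 by SN2, forming C31–C33. The closest known reaction type is the copper-catalysed asymmetric conjugate addition of Grignard reagents to 2-methylcycloalkenones with in-flask trans-selective enolate alkylation. No ring is closed. C11 is set by the chiral diphosphine, which selects the enone face that receives vinyl, and C31 by the new C11 vinyl group, which makes allyl iodide approach the enolate from the opposite face (vinyl and allyl trans). The step needs 1,4- over 1,2-addition (soft copper nucleophile at −78 °C), C- over O-alkylation and one enolate regioisomer (the enolate is generated by the conjugate addition itself and activated by DMPU), and the methoxy groups sit on C8, γ to the carbonyl, so the enolate cannot expel them.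

Step 4
Reactants: 7 (2R,3R)-2-allyl-4,4-dimethoxy-2-methyl-3-vinylcyclohexan-1-one
Product: 9 (2R,3R)-2-(3-hydroxypropyl)-4,4-dimethoxy-2-methyl-3-vinylcyclohexan-1-one, via B-alkyl disiamylborane 8 (not isolated)
Conditions: (Sia)2BH (1.2 equiv), THF, 0 °C; then H2O2, aq. NaOH, 0 °C
Reagents that add atoms: hydrogen peroxide, OO
Why: Hydroboration–oxidation: the bulky dialkylborane should add anti-Markovnikov to the unhindered allyl terminus much faster than to the vinyl group wedged between the quaternary carbons C8 and C31 or to the α-quaternary ketone, and C–B oxidation gives the primary alcohol at C35.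

Step 5
Reactants: 9 (2R,3R)-2-(3-hydroxypropyl)-4,4-dimethoxy-2-methyl-3-vinylcyclohexan-1-one
Product: 10 3-[(1R,2R)-3,3-dimethoxy-1-methyl-6-oxo-2-vinylcyclohexyl]propanal
Conditions: Dess–Martin periodinane, NaHCO3, CH2Cl2, 0 °C → rt
Reagents that add atoms: none
Why: Dess–Martin oxidation takes the primary alcohol to the aldehyde under buffered conditions that leave ketal, ketone and alkene untouched.

Step 6
Reactants: 10 3-[(1R,2R)-3,3-dimethoxy-1-methyl-6-oxo-2-vinylcyclohexyl]propanal
Product: 11 (2R,3R)-4,4-dimethoxy-2-methyl-2-(4-methylpent-3-en-1-yl)-3-vinylcyclohexan-1-one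
Conditions: i-PrPPh3I, n-BuLi, THF, 0 °C; then 10, −78 → 0 °C
Reagents that add atoms: isopropyltriphenylphosphonium iodide, CC(C)[P+](c1ccccc1)(c1ccccc1)c1ccccc1.[I-]
Why: Wittig olefination: the non-stabilised isopropylidene ylide reacts with the aldehyde at low temperature while the α-quaternary ketone is too hindered to compete, bringing in C2 with its two methyl groups as a trisubstituted alkene.

Step 7
Reactants: 11 (2R,3R)-4,4-dimethoxy-2-methyl-2-(4-methylpent-3-en-1-yl)-3-vinylcyclohexan-1-one
Product: 12 (1R,2R,3R)-4,4-dimethoxy-2-methyl-2-(4-methylpent-3-en-1-yl)-3-vinylcyclohexan-1-ol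
Conditions: NaBH4, MeOH, −20 °C
Reagents that add atoms: none
Why: Hydride reduction: borohydride should attack the C5 carbonyl from the face opposite the C31 methyl and the C11 vinyl group, giving the C5 alcohol cis to the methyl (equatorial in the chair needed later), which sets C5.

Step 8
Reactants: 12 (1R,2R,3R)-4,4-dimethoxy-2-methyl-2-(4-methylpent-3-en-1-yl)-3-vinylcyclohexan-1-ol
Product: 13 (1R,2R,3R)-2-{2-[(2R)-3,3-dimethyloxiran-2-yl]ethyl}-4,4-dimethoxy-2-methyl-3-vinylcyclohexan-1-ol
Conditions: D-fructose-derived Shi ketone (30 mol%), KHSO5 (as 2KHSO5·KHSO4·K2SO4), K2CO3, Bu4NHSO4, MeCN/CH2(OMe)2/aq. buffer (pH 10.5), 0 °C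
Reagents that add atoms: potassium peroxymonosulfate, [K+].[O-]S(=O)(=O)OO
Why: Shi epoxidation: the chiral dioxirane epoxidises the electron-rich trisubstituted alkene in preference to the monosubstituted vinyl group, and its spiro transition state should deliver oxygen to the face that makes C35 (R).

Step 9
Reactants: 13 (1R,2R,3R)-2-{2-[(2R)-3,3-dimethyloxiran-2-yl]ethyl}-4,4-dimethoxy-2-methyl-3-vinylcyclohexan-1-ol
Product: 14 (3R,5aR,6R,9aR)-7,7-dimethoxy-2,2,5a-trimethyl-6-vinyldecahydro-1-benzoxepin-3-ol (trans-fused)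
Conditions: camphorsulfonic acid (10 mol%), CH2Cl2, −20 → 0 °C
Reagents that add atoms: none
Why: Acid-promoted 7-endo-tet epoxide opening: the protonated trisubstituted epoxide develops positive charge at tertiary C2, which the C5 hydroxyl captures while the C35–O bond stays intact, so C35 keeps its configuration and the trans-fused oxepane forms.

Step 10
Reactants: 14 (3R,5aR,6R,9aR)-7,7-dimethoxy-2,2,5a-trimethyl-6-vinyldecahydro-1-benzoxepin-3-ol
Product: 15 (3R,5aR,6R,9aR)-3-hydroxy-2,2,5a-trimethyl-6-vinyloctahydro-1-benzoxepin-7(2H)-one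
Conditions: pyridinium p-toluenesulfonate (20 mol%), acetone/H2O (10:1), rt
Reagents that add atoms: water, O
Why: Mild acid-catalysed ketal hydrolysis unmasks the C8 ketone; C11 is now epimerisable but already has its vinyl group equatorial, and the weak acid should not move the β,γ-alkene into conjugation.

Step 11
Reactants: 15 (3R,5aR,6R,9aR)-3-hydroxy-2,2,5a-trimethyl-6-vinyloctahydro-1-benzoxepin-7(2H)-one
Product: 16 (3R,5aR,6R,7S,9aR)-2,2,5a,7-tetramethyl-6-vinyldecahydro-1-benzoxepine-3,7-diol
Conditions: MeLi (3.5 equiv), CeCl3 (3.5 equiv), THF, −78 °C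
Reagents that add atoms: methyllithium, [Li]C
Why: 1,2-Addition of a weakly basic methylcerium reagent, which should not enolise the β,γ-unsaturated ketone; the axial C31 methyl blocks axial attack, so the methyl enters equatorially and the C8 hydroxyl becomes axial, which sets C8.

Step 12
Reactants: 16 (3R,5aR,6R,7S,9aR)-2,2,5a,7-tetramethyl-6-vinyldecahydro-1-benzoxepine-3,7-diol
Product: 17 (3R,5aR,6R,7S,9aR)-2,2,5a,7-tetramethyl-3-(triethylsilyloxy)-6-vinyldecahydro-1-benzoxepin-7-ol
Conditions: Et3SiOTf (1.1 equiv), 2,6-lutidine, CH2Cl2, −78 °C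
Reagents that add atoms: triethylsilyl trifluoromethanesulfonate, CC[Si](CC)(CC)OS(=O)(=O)C(F)(F)F
Why: Silylation with a limiting amount of silyl triflate at low temperature protects the secondary C35 hydroxyl and leaves the hindered axial tertiary C8 hydroxyl free.

**Right half (hydroazulene enol triflate)**

Step 13
Reactants: 18 (R)-(−)-linalool
Product: 19 (R)-1-methylcyclopent-2-en-1-ol
Conditions: second-generation Grubbs catalyst RuCl2(=CHPh)(PCy3)(H2IMes) (0.5 mol%), CH2Cl2, rt
Reagents that add atoms: none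
Why: Ring-closing metathesis joins the vinyl group and the trisubstituted alkene with loss of 2-methylpropene; the tertiary carbinol stereocentre (the future C25) is not touched.

Step 14
Reactants: 19 (R)-1-methylcyclopent-2-en-1-ol
Product: 20 (1S,2R,5S)-2-methyl-6-oxabicyclo[3.1.0]hexan-2-ol (epoxide cis to the hydroxyl)
Conditions: VO(acac)2 (2 mol%), t-BuOOH, CH2Cl2, 0 °C → rt
Reagents that add atoms: tert-butyl hydroperoxide, CC(C)(C)OO
Why: Hydroxyl-directed epoxidation: the vanadium alkoxide delivers the peroxide oxygen to the alkene face cis to the tertiary hydroxyl.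

Step 15
Reactants: 20 (1S,2R,5S)-2-methyl-6-oxabicyclo[3.1.0]hexan-2-ol
Product: 21 2-[(1S,2S,3R)-2,3-dihydroxy-3-methylcyclopentyl]-2-methylpropanenitrile (cis-diol; nitrile-bearing group trans to both hydroxyls)
Conditions: i-PrCN, LiN(i-Pr)2 (2.5 equiv each), THF, −78 °C; then 20, −78 °C → rt
Reagents that add atoms: isobutyronitrile, CC(C)C#N
Why: SN2 epoxide opening by the lithiated nitrile at the epoxide carbon remote from the quaternary carbinol, with inversion, sets C22 (C22–C28 bond trans to the C25 oxygen) and brings in C28 with its two methyl groups and C14 as the nitrile carbon.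

Step 16
Reactants: 21 2-[(1S,2S,3R)-2,3-dihydroxy-3-methylcyclopentyl]-2-methylpropanenitrile
Product: 22 2-[(1S,3R)-3-hydroxy-3-methyl-2-oxocyclopentyl]-2-methylpropanenitrile
Conditions: SO3·pyridine, DMSO, i-Pr2NEt, CH2Cl2, 0 °C
Reagents that add atoms: none
Why: Parikh–Doering oxidation takes the secondary alcohol to the ketone without cleaving the 1,2-diol and leaves the tertiary alcohol alone.

Step 17
Reactants: 22 2-[(1S,3R)-3-hydroxy-3-methyl-2-oxocyclopentyl]-2-methylpropanenitrile
Product: 23 2-methyl-2-[(1S,3R)-3-methyl-2-oxo-3-(triethylsilyloxy)cyclopentyl]propanenitrile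
Conditions: Et3SiOTf, 2,6-lutidine, CH2Cl2, −78 → 0 °C
Reagents that add atoms: triethylsilyl trifluoromethanesulfonate, CC[Si](CC)(CC)OS(=O)(=O)C(F)(F)F
Why: Silyl triflate silylation masks the tertiary hydroxyl, which would otherwise consume the organolithium and boron reagents of the following steps.

Step 18
Reactants: 23 2-methyl-2-[(1S,3R)-3-methyl-2-oxo-3-(triethylsilyloxy)cyclopentyl]propanenitrile
Product: 24 2-methyl-2-[(1S,3R)-3-methyl-2-methylidene-3-(triethylsilyloxy)cyclopentyl]propanenitrile
Conditions: Zn, CH2Br2, TiCl4, THF/CH2Cl2, 0 °C → rt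
Reagents that add atoms: dibromomethane, BrCBr
Why: Lombardo methylenation: the non-basic titanium–zinc methylene reagent converts the hindered, epimerisable C21 ketone into the exocyclic alkene needed for the later metathesis, without scrambling C22 or touching the nitrile.

Step 19
Reactants: 24 2-methyl-2-[(1S,3R)-3-methyl-2-methylidene-3-(triethylsilyloxy)cyclopentyl]propanenitrile
Product: 26 2-methyl-2-[(3R)-3-methyl-2-methylidene-3-(triethylsilyloxy)cyclopentyl]pentan-3-one (ring substituent at C22 trans to the silyloxy group, as in 24), via N-lithio ketimine 25 (not isolated)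
Conditions: EtLi, THF, −78 → 0 °C; then AcOH/NaOAc buffer (pH 5), THF/H2O, rt
Reagents that add atoms: ethyllithium, [Li]CC; water, O
Why: Organolithium addition to the non-enolisable tertiary nitrile stops at the N-lithio ketimine, which is hydrolysed at pH 5 to the ethyl ketone (C14 carbonyl with C16 and C17) without loss of the silyl ether.

Step 20
Reactants: 26 2-methyl-2-[(3R)-3-methyl-2-methylidene-3-(triethylsilyloxy)cyclopentyl]pentan-3-one
Product: 28 (4S,5R)-5-hydroxy-2,4-dimethyl-2-[(3R)-3-methyl-2-methylidene-3-(triethylsilyloxy)cyclopentyl]hept-6-en-3-one (ring configuration as in 26), via Z-enol diisopinocampheylborinate 27 (not isolated)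
Conditions: (−)-(Ipc)2BOTf, i-Pr2NEt, CH2Cl2, −78 °C; CH2=CHCHO, −78 → −20 °C; then H2O2, MeOH, pH 7 buffer, 0 °C
Reagents that add atoms: acrolein, C=CC=O
Why: Boron-mediated syn-aldol reaction: only the ethyl side can enolise, the Z-enol borinate adds through a chair transition state, and the isopinocampheyl ligands select the aldehyde face, which sets C18 under reagent control (C16 is set as well but is lost later).

Step 21
Reactants: 28 (4S,5R)-5-hydroxy-2,4-dimethyl-2-[(3R)-3-methyl-2-methylidene-3-(triethylsilyloxy)cyclopentyl]hept-6-en-3-one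
Product: 29 7-hydroxy-1,4,4,6-tetramethyl-1-(triethylsilyloxy)-2,3,3a,4,6,7-hexahydroazulen-5(1H)-one (C20=C21 alkene; 16S,18R; C25 oxygen and H22 on the same face)
Conditions: second-generation Hoveyda–Grubbs catalyst RuCl2(=CH-C6H4-2-O-i-Pr)(H2IMes) (10 mol%), toluene, 80 °C
Reagents that add atoms: none
Why: Ring-closing metathesis: the ruthenium carbene formed at the monosubstituted vinyl group closes onto the 1,1-disubstituted exocyclic alkene with loss of ethene, forming the seven-membered ring and its C20=C21 bond.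

Step 22
Reactants: 29 7-hydroxy-1,4,4,6-tetramethyl-1-(triethylsilyloxy)-2,3,3a,4,6,7-hexahydroazulen-5(1H)-one
Product: 30 cis-fused 7-hydroxy-1,4,4,6-tetramethyl-1-(triethylsilyloxy)octahydroazulen-5(1H)-one (H21, H22, C18 hydroxyl and C25 oxygen all on one face)
Conditions: H2 (1 atm), [Ir(cod)(PCy3)(py)]PF6 (5 mol%), CH2Cl2, rt
Reagents that add atoms: none
Why: Hydroxyl-directed hydrogenation: the cationic iridium catalyst binds the allylic C18 hydroxyl and adds hydrogen to the same face of the trisubstituted alkene, which sets C21 and gives the cis ring fusion.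

Step 23
Reactants: 30 cis-fused 7-hydroxy-1,4,4,6-tetramethyl-1-(triethylsilyloxy)octahydroazulen-5(1H)-one
Product: 31 cis-fused 1,4,4,6-tetramethyl-1,7-bis(triethylsilyloxy)octahydroazulen-5(1H)-one (configuration as in 30)
Conditions: Et3SiOTf, 2,6-lutidine, CH2Cl2, −78 °C
Reagents that add atoms: triethylsilyl trifluoromethanesulfonate, CC[Si](CC)(CC)OS(=O)(=O)C(F)(F)F
Why: Silylation protects the C18 hydroxyl so that the ketone can be enolised in the next step.

Step 24
Reactants: 31 cis-fused 1,4,4,6-tetramethyl-1,7-bis(triethylsilyloxy)octahydroazulen-5(1H)-one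
Product: 33 cis-fused 1,4,4,6-tetramethyl-1,7-bis(triethylsilyloxy)-1,2,3,3a,4,7,8,8a-octahydroazulen-5-yl trifluoromethanesulfonate (C14=C16 enol triflate), via potassium enolate 32 (not isolated)
Conditions: KN(SiMe3)2, THF, −78 °C; then PhNTf2, −78 → −20 °C
Reagents that add atoms: N-phenylbis(trifluoromethanesulfonimide), O=S(=O)(N(c1ccccc1)S(=O)(=O)C(F)(F)F)C(F)(F)F
Why: Enol triflate formation: C16 is the only enolisable position (C28 is quaternary), so the enolate forms regiospecifically and is O-sulfonylated at low temperature before the β-silyloxy group can be eliminated.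

**Union and completion**

Step 25
Reactants: 17 (3R,5aR,6R,7S,9aR)-2,2,5a,7-tetramethyl-3-(triethylsilyloxy)-6-vinyldecahydro-1-benzoxepin-7-ol; 33 hydroazulenyl trifluoromethanesulfonate
Product: 35 tris(triethylsilyl) ether (at O on C35, C18 and C25) of the C14=C16 alkene tetraol 36, via B-alkyl-9-BBN 34 (not isolated)
Conditions: 9-BBN-H dimer (3 equiv), THF, rt → 50 °C; then 33, Pd(dppf)Cl2 (10 mol%), AsPh3, Cs2CO3, DMF/H2O, rt → 50 °C
Reagents that add atoms: none
Why: B-alkyl Suzuki–Miyaura coupling: 9-BBN adds anti-Markovnikov to the only alkene of 17 (the excess accommodates the free tertiary hydroxyl), and the primary alkylborane transmetalates to the palladium species formed by oxidative addition into the enol triflate, forming C13–C14 as known for triflates of 2,2,6-trisubstituted cycloalkanones.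

Step 26
Reactants: 35 tris(triethylsilyl) ether of 36
Product: 36 C14=C16 alkene tetraol (free hydroxyls at C35, C8, C18 and C25; the target without its epoxide oxygen)
Conditions: Bu4NF, THF, rt → 40 °C
Reagents that add atoms: none
Why: Fluoride-mediated desilylation removes all three triethylsilyl groups under basic conditions that do not ionise the allylic alcohol.

Step 27
Reactants: 36 C14=C16 alkene tetraol
Product: 37 CNP0203623.2
Conditions: VO(acac)2 (5 mol%), t-BuOOH, CH2Cl2, 0 °C
Reagents that add atoms: tert-butyl hydroperoxide, CC(C)(C)OO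
Why: Hydroxyl-directed epoxidation: vanadium bound to the allylic C18 hydroxyl delivers oxygen to the cis face of the only alkene, which sets C14 and C16, and the neutral conditions spare the acid-sensitive epoxide.

**Compound list**

1 | 4-methoxy-2-methylphenol | COc1ccc(O)c(C)c1 | starting material
2 | 4,4-dimethoxy-2-methylcyclohexa-2,5-dien-1-one | COC1(OC)C=CC(=O)C(C)=C1 | intermediate
3 | 4,4-dimethoxy-2-methylcyclohex-2-en-1-one | COC1(OC)CCC(=O)C(C)=C1 | intermediate
4 | vinylmagnesium bromide | C=C[Mg]Br | starting material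
5 | allyl iodide | C=CCI | starting material
6 | bromomagnesium enolate of (3R)-4,4-dimethoxy-2-methyl-3-vinylcyclohexanone (not isolated) | Br[Mg]OC1=C(C)[C@@H](C=C)C(OC)(OC)CC1 | intermediate
7 | (2R,3R)-2-allyl-4,4-dimethoxy-2-methyl-3-vinylcyclohexan-1-one | O=C1CCC(OC)(OC)[C@H](C=C)[C@@]1(C)CC=C | intermediate
8 | B-alkyl disiamylborane from the allyl group of 7 (not isolated) | O=C1CCC(OC)(OC)[C@H](C=C)[C@@]1(C)CCCB(C(C)C(C)C)C(C)C(C)C | intermediate
9 | (2R,3R)-2-(3-hydroxypropyl)-4,4-dimethoxy-2-methyl-3-vinylcyclohexan-1-one | O=C1CCC(OC)(OC)[C@H](C=C)[C@@]1(C)CCCO | intermediate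
10 | 3-[(1R,2R)-3,3-dimethoxy-1-methyl-6-oxo-2-vinylcyclohexyl]propanal | O=C1CCC(OC)(OC)[C@H](C=C)[C@@]1(C)CCC=O | intermediate
11 | (2R,3R)-4,4-dimethoxy-2-methyl-2-(4-methylpent-3-en-1-yl)-3-vinylcyclohexan-1-one | O=C1CCC(OC)(OC)[C@H](C=C)[C@@]1(C)CCC=C(C)C | intermediate
12 | (1R,2R,3R)-4,4-dimethoxy-2-methyl-2-(4-methylpent-3-en-1-yl)-3-vinylcyclohexan-1-ol | O[C@@H]1CCC(OC)(OC)[C@H](C=C)[C@@]1(C)CCC=C(C)C | intermediate
13 | (1R,2R,3R)-2-{2-[(2R)-3,3-dimethyloxiran-2-yl]ethyl}-4,4-dimethoxy-2-methyl-3-vinylcyclohexan-1-ol | O[C@@H]1CCC(OC)(OC)[C@H](C=C)[C@@]1(C)CC[C@H]2OC2(C)C | intermediate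
14 | (3R,5aR,6R,9aR)-7,7-dimethoxy-2,2,5a-trimethyl-6-vinyldecahydro-1-benzoxepin-3-ol | CC1(C)O[C@@H]2CCC(OC)(OC)[C@H](C=C)[C@@]2(C)CC[C@H]1O | intermediate
15 | (3R,5aR,6R,9aR)-3-hydroxy-2,2,5a-trimethyl-6-vinyloctahydro-1-benzoxepin-7(2H)-one | CC1(C)O[C@@H]2CCC(=O)[C@H](C=C)[C@@]2(C)CC[C@H]1O | intermediate
16 | (3R,5aR,6R,7S,9aR)-2,2,5a,7-tetramethyl-6-vinyldecahydro-1-benzoxepine-3,7-diol | CC1(C)O[C@@H]2CC[C@](C)(O)[C@H](C=C)[C@@]2(C)CC[C@H]1O | intermediate
17 | (3R,5aR,6R,7S,9aR)-2,2,5a,7-tetramethyl-3-(triethylsilyloxy)-6-vinyldecahydro-1-benzoxepin-7-ol | CC1(C)O[C@@H]2CC[C@](C)(O)[C@H](C=C)[C@@]2(C)CC[C@H]1O[Si](CC)(CC)CC | intermediate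
18 | (R)-(−)-linalool | C=C[C@](C)(O)CCC=C(C)C | starting material
19 | (R)-1-methylcyclopent-2-en-1-ol | C[C@@]1(O)CCC=C1 | intermediate
20 | (1S,2R,5S)-2-methyl-6-oxabicyclo[3.1.0]hexan-2-ol | C[C@@]1(O)CC[C@@H]2O[C@H]12 | intermediate
21 | 2-[(1S,2S,3R)-2,3-dihydroxy-3-methylcyclopentyl]-2-methylpropanenitrile | C[C@@]1(O)CC[C@@H](C(C)(C)C#N)[C@@H]1O | intermediate
22 | 2-[(1S,3R)-3-hydroxy-3-methyl-2-oxocyclopentyl]-2-methylpropanenitrile | C[C@@]1(O)CC[C@@H](C(C)(C)C#N)C1=O | intermediate
23 | 2-methyl-2-[(1S,3R)-3-methyl-2-oxo-3-(triethylsilyloxy)cyclopentyl]propanenitrile | C[C@@]1(O[Si](CC)(CC)CC)CC[C@@H](C(C)(C)C#N)C1=O | intermediate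
24 | 2-methyl-2-[(1S,3R)-3-methyl-2-methylidene-3-(triethylsilyloxy)cyclopentyl]propanenitrile | C[C@@]1(O[Si](CC)(CC)CC)CC[C@@H](C(C)(C)C#N)C1=C | intermediate
25 | N-lithio ketimine from 24 and ethyllithium (not isolated) | C[C@@]1(O[Si](CC)(CC)CC)CC[C@@H](C(C)(C)C(CC)=N[Li])C1=C | intermediate
26 | 2-methyl-2-[(3R)-3-methyl-2-methylidene-3-(triethylsilyloxy)cyclopentyl]pentan-3-one (C22 substituent trans to the silyloxy group) | C[C@@]1(O[Si](CC)(CC)CC)CC[C@@H](C(C)(C)C(=O)CC)C1=C | intermediate
27 | Z-enol diisopinocampheylborinate of 26 (not isolated) | C/C=C(OB([C@@H]1C[C@@H]2C[C@H]([C@H]1C)C2(C)C)[C@@H]1C[C@@H]2C[C@H]([C@H]1C)C2(C)C)/C(C)(C)[C@@H]1CC[C@@](C)(O[Si](CC)(CC)CC)C1=C | intermediate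
28 | (4S,5R)-5-hydroxy-2,4-dimethyl-2-[(3R)-3-methyl-2-methylidene-3-(triethylsilyloxy)cyclopentyl]hept-6-en-3-one | C[C@@]1(O[Si](CC)(CC)CC)CC[C@@H](C(C)(C)C(=O)[C@@H](C)[C@H](O)C=C)C1=C | intermediate
29 | 7-hydroxy-1,4,4,6-tetramethyl-1-(triethylsilyloxy)-2,3,3a,4,6,7-hexahydroazulen-5(1H)-one | O=C1[C@@H](C)[C@H](O)C=C2[C@@H](CC[C@@]2(C)O[Si](CC)(CC)CC)C1(C)C | intermediate
30 | cis-fused 7-hydroxy-1,4,4,6-tetramethyl-1-(triethylsilyloxy)octahydroazulen-5(1H)-one | O=C1[C@@H](C)[C@H](O)C[C@@H]2[C@@H](CC[C@@]2(C)O[Si](CC)(CC)CC)C1(C)C | intermediate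
31 | cis-fused 1,4,4,6-tetramethyl-1,7-bis(triethylsilyloxy)octahydroazulen-5(1H)-one | O=C1[C@@H](C)[C@H](O[Si](CC)(CC)CC)C[C@@H]2[C@@H](CC[C@@]2(C)O[Si](CC)(CC)CC)C1(C)C | intermediate
32 | potassium enolate of 31 (not isolated) | [K]OC1=C(C)[C@H](O[Si](CC)(CC)CC)C[C@@H]2[C@@H](CC[C@@]2(C)O[Si](CC)(CC)CC)C1(C)C | intermediate
33 | cis-fused 1,4,4,6-tetramethyl-1,7-bis(triethylsilyloxy)-1,2,3,3a,4,7,8,8a-octahydroazulen-5-yl trifluoromethanesulfonate | O=S(=O)(OC1=C(C)[C@H](O[Si](CC)(CC)CC)C[C@@H]2[C@@H](CC[C@@]2(C)O[Si](CC)(CC)CC)C1(C)C)C(F)(F)F | intermediate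
34 | B-alkyl-9-BBN from the vinyl group of 17 (not isolated) | CC1(C)O[C@@H]2CC[C@](C)(O)[C@H](CCB3C4CCCC3CCC4)[C@@]2(C)CC[C@H]1O[Si](CC)(CC)CC | intermediate
35 | coupled C14=C16 alkene, triethylsilyl ethers at C35, C18 and C25, free hydroxyl at C8 | CC1(C)O[C@@H]2CC[C@](C)(O)[C@H](CCC3=C(C)[C@H](O[Si](CC)(CC)CC)C[C@@H]4[C@@H](CC[C@@]4(C)O[Si](CC)(CC)CC)C3(C)C)[C@@]2(C)CC[C@H]1O[Si](CC)(CC)CC | intermediate
36 | C14=C16 alkene tetraol | CC1(C)O[C@@H]2CC[C@](C)(O)[C@H](CCC3=C(C)[C@H](O)C[C@@H]4[C@@H](CC[C@@]4(C)O)C3(C)C)[C@@]2(C)CC[C@H]1O | intermediate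
37 | CNP0203623.2 | CC1(C)O[C@@H]2CC[C@](C)(O)[C@H](CC[C@@]34O[C@]3(C)[C@H](O)C[C@@H]3[C@@H](CC[C@@]3(C)O)C4(C)C)[C@@]2(C)CC[C@H]1O | target

**Step count and risk**

Total step count: 27. Longest linear sequence: 15 steps (steps 1–12, then 25–27; the branch of steps 13–24 followed by 25–27 is equally long).

Steps most likely to fail, most doubtful first:

Step 9. The C5 hydroxyl may attack the secondary epoxide carbon C35 instead (6-exo closure to a tetrahydropyran carbinol), or the opened epoxide may rearrange by hydride shift to a ketone. The fallback makes the same C5–O–C2 bond in an exo sense, where ring size and Markovnikov preference point the same way. Setting out from epoxide 13, diethylaluminium 2,2,6,6-tetramethylpiperidide (from Et2AlCl and the lithium amide, benzene, 0 °C) should isomerise the epoxide to the allylic alcohol F1, with the C35 oxygen retained and C2 as an isopropenyl carbon. Intramolecular alkoxymercuration with Hg(OCOCF3)2 (MeCN, 0 °C) should then add the C5 hydroxyl to the tertiary alkene carbon (7-exo) to give the organomercurial F2. Reductive demercuration (NaBH4, aq. NaOH) comes back to the route at 14.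

Step 21. The ruthenium carbene may fail to engage the exocyclic methylene, which is flanked by the silyloxy-bearing quaternary C25 and the branched C22, so that oligomerisation or allylic alcohol isomerisation takes over. The fallback closes the seven-membered ring at the less hindered C16=C18 position instead. Setting out from nitrile 24, hydroboration of the methylene with 9-BBN-H (expected from the face opposite the C22 substituent and the C25 methyl) gives the B-alkyl-9-BBN F3. Coupling in the same flask with vinyl bromide (Pd(dppf)Cl2, K3PO4, DMF) gives the allyl nitrile F4. Isopropenylmagnesium bromide adds to the nitrile to give the bromomagnesium ketimide F5, which is hydrolysed (pH 5 buffer) to the dienone F6. Ring-closing metathesis (second-generation Grubbs catalyst, CH2Cl2, 40 °C) gives the bicyclic α-methyl enone F7. Copper-catalysed conjugate borylation (CuCl, NaOt-Bu, a chiral bisphosphine chosen for 18R, B2pin2, MeOH, THF) gives the β-boryl ketone F8, and oxidation (NaBO3, THF/H2O) gives 30 together with its C16 epimer F9. Both are taken through step 23 (31 and its C16 epimer F10) and step 24, where C16 becomes sp2, so this path comes back to the route at 30 and converges fully at 33.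

Step 3. The vinylcopper species may add with poor enantioface selectivity, or transfer slowly to the β-carbon next to the ketal so that 1,2-addition competes. The fallback gives up catalytic asymmetric induction and resolves instead. Setting out from enone 3, a ligand-free copper-mediated addition (CH2=CHMgBr, CuI, Me3SiCl, THF, −78 °C), with the enolate regenerated by MeLi and allylated with allyl iodide, gives the racemic trans ketone F11. NaBH4 reduction gives the racemic alcohol F12. Esterification with (S)-O-methylmandelic acid (DCC, DMAP) gives the (1R,2R,3R) mandelate F13 and the diastereomeric mandelate F14, which are separated by chromatography. Reductive cleavage of F13 (i-Bu2AlH, CH2Cl2, −78 °C) gives the resolved alcohol F15, and Dess–Martin oxidation comes back to the route at 7.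

Further compounds

F1 | step 9 | (1R,2R,3R)-2-[(3R)-3-hydroxy-4-methylpent-4-en-1-yl]-4,4-dimethoxy-2-methyl-3-vinylcyclohexan-1-ol | O[C@@H]1CCC(OC)(OC)[C@H](C=C)[C@@]1(C)CC[C@@H](O)C(C)=C
F2 | step 9 | oxepane 14 carrying CH2HgOCOCF3 in place of one C2 methyl (both C2 epimers) | FC(F)(F)C(=O)O[Hg]CC1(C)O[C@@H]2CCC(OC)(OC)[C@H](C=C)[C@@]2(C)CC[C@H]1O
F3 | step 21 | B-alkyl-9-BBN from the methylene group of 24 (C21–CH2B cis to the C22 substituent) | C[C@@]1(O[Si](CC)(CC)CC)CC[C@@H](C(C)(C)C#N)[C@H]1CB1C2CCCC1CCC2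
F4 | step 21 | 2-[2-allyl-3-methyl-3-(triethylsilyloxy)cyclopentyl]-2-methylpropanenitrile (allyl cis to the nitrile-bearing group, trans to the silyloxy group) | C[C@@]1(O[Si](CC)(CC)CC)CC[C@@H](C(C)(C)C#N)[C@H]1CC=C
F5 | step 21 | bromomagnesium ketimide from F4 and isopropenylmagnesium bromide | C[C@@]1(O[Si](CC)(CC)CC)CC[C@@H](C(C)(C)C(=N[Mg]Br)C(C)=C)[C@H]1CC=C
F6 | step 21 | 4-[2-allyl-3-methyl-3-(triethylsilyloxy)cyclopentyl]-2,4-dimethylpent-1-en-3-one (configuration as in F4) | C[C@@]1(O[Si](CC)(CC)CC)CC[C@@H](C(C)(C)C(=O)C(C)=C)[C@H]1CC=C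
F7 | step 21 | cis-fused 1,4,4,6-tetramethyl-1-(triethylsilyloxy)-2,3,3a,4,8,8a-hexahydroazulen-5(1H)-one | O=C1C(C)=CC[C@@H]2[C@@H](CC[C@@]2(C)O[Si](CC)(CC)CC)C1(C)C
F8 | step 21 | cis-fused 7-(pinacolatoboryl)-1,4,4,6-tetramethyl-1-(triethylsilyloxy)octahydroazulen-5(1H)-one (boron on the face of the later C18 hydroxyl; both C16 epimers) | O=C1C(C)[C@H](B2OC(C)(C)C(C)(C)O2)C[C@@H]3[C@@H](CC[C@@]3(C)O[Si](CC)(CC)CC)C1(C)C
F9 | step 21 | C16 epimer of 30 | O=C1[C@H](C)[C@H](O)C[C@@H]2[C@@H](CC[C@@]2(C)O[Si](CC)(CC)CC)C1(C)C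
F10 | step 21 | C16 epimer of 31 | O=C1[C@H](C)[C@H](O[Si](CC)(CC)CC)C[C@@H]2[C@@H](CC[C@@]2(C)O[Si](CC)(CC)CC)C1(C)C
F11 | step 3 | racemic trans-2-allyl-4,4-dimethoxy-2-methyl-3-vinylcyclohexan-1-one (7 and its enantiomer) | O=C1CCC(OC)(OC)[C@H](C=C)[C@@]1(C)CC=C.O=C1CCC(OC)(OC)[C@@H](C=C)[C@]1(C)CC=C
F12 | step 3 | racemic 2-allyl-4,4-dimethoxy-2-methyl-3-vinylcyclohexan-1-ol (hydroxyl cis to methyl and vinyl; both enantiomers) | O[C@@H]1CCC(OC)(OC)[C@H](C=C)[C@@]1(C)CC=C.O[C@H]1CCC(OC)(OC)[C@@H](C=C)[C@]1(C)CC=C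
F13 | step 3 | (1R,2R,3R)-2-allyl-4,4-dimethoxy-2-methyl-3-vinylcyclohexyl (S)-2-methoxy-2-phenylacetate | CO[C@H](C(=O)O[C@@H]1CCC(OC)(OC)[C@H](C=C)[C@@]1(C)CC=C)c1ccccc1
F14 | step 3 | (1S,2S,3S)-2-allyl-4,4-dimethoxy-2-methyl-3-vinylcyclohexyl (S)-2-methoxy-2-phenylacetate | CO[C@H](C(=O)O[C@H]1CCC(OC)(OC)[C@@H](C=C)[C@]1(C)CC=C)c1ccccc1
F15 | step 3 | (1R,2R,3R)-2-allyl-4,4-dimethoxy-2-methyl-3-vinylcyclohexan-1-ol | O[C@@H]1CCC(OC)(OC)[C@H](C=C)[C@@]1(C)CC=C
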